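**Retrosynthetic overview** (halimane numbering: C4 ester-bearing quaternary carbon, C5 ring-fusion CH, C10=C1 ring alkene, C8 CHMe, C9 quaternary carbon carrying C11–C16, C18 ester carbon)
1. The Z-cinnamate is traced back to a C15 phenylpropiolate (alkyne semihydrogenation), the C15 alcohol and the C18 acid.
2. The strategy rests on the array C18(=O)–C4–C5–C10=C1, a γ,δ-unsaturated acid whose C1 is tied back to C4 through C2–C3. Ring A (C1–C2–C3–C4–C5–C10) is therefore the [3,3] isomer of the silyl ketene acetal of a δ-lactone (ring O–C18–C4–C3–C2–C1, oxygen on C1) that carries ring B as a cyclohex-1-enyl group (C10=C5) on C1.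
3. The lactone comes from a 1R carbinol: Nozaki–Hiyama–Kishi union (C10–C1) of the ring B enol triflate with a C1–C4/C18 aldehyde ester, then oxidation and CBS reduction.
4. Ring B is bought as 2-methylcyclohexenone; C8 comes from catalytic asymmetric methyl addition, C9 from Mukaiyama–Michael addition to methyl vinyl ketone, the 13E unit from Horner–Wadsworth–Emmons olefination.
5. Ring order: ring B (bought), temporary δ-lactone ring, ring A by ring contraction, cinnamate last.

Key step: step 15

**Remarks**
- RB denotes the ring B unit (5R,6S)-6-[(3E)-5-(tert-butyldimethylsilyloxy)-3-methylpent-3-en-1-yl]-5,6-dimethylcyclohex-1-en-1-yl, attached through its C1 (halimane C10).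
- Assumption: in step 1 the enantiomer of the phosphoramidite ligand is the one that delivers methyl to give the 3R (halimane 8R) centre; if the sense of induction proves opposite, the mirror-image ligand is used.
- Compounds 19 to 23 are carried as mixtures at C4, because step 15 makes C4 planar before it is set.

**Step 1**
Reactants: 1 2-methylcyclohex-2-en-1-one
Product: 3 trimethyl{[(3R)-2,3-dimethylcyclohex-1-en-1-yl]oxy}silane, via dimethylaluminium enolate 2 (not isolated)
Conditions: Me3Al, CuTC (copper thiophene-2-carboxylate, 2 mol%), chiral binaphthol phosphoramidite (4 mol%), Et2O, −30 °C; then TMSOTf, THF, −30 → 0 °C; Et3N, aq. NaHCO3 work-up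
Reagents that add atoms: trimethylaluminium, C[Al](C)C; trimethylsilyl triflate, C[Si](C)(C)OS(=O)(=O)C(F)(F)F
Why: Copper-catalysed asymmetric conjugate addition of the methyl group under ligand control should set C8 as R, and O-silylation of the aluminium enolate keeps the C9=C10 enolate regiochemistry for the next step.

**Step 2**
Reactants: 3 trimethyl{[(3R)-2,3-dimethylcyclohex-1-en-1-yl]oxy}silane; 4 methyl vinyl ketone
Product: 5 (2S,3R)-2,3-dimethyl-2-(3-oxobutyl)cyclohexan-1-one
Conditions: BF3·OEt2, i-PrOH, CH2Cl2, −78 °C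
Reagents that add atoms: none
Why: In this Mukaiyama–Michael addition the tetrasubstituted silyl enol ether should attack the activated enone through C9 on the face anti to the pseudoaxial C8 methyl, so the chain ends up trans to that methyl and the two methyls cis (9S), while isopropanol takes up the silyl group and stops the reaction at the 1,5-diketone.

**Step 3**
Reactants: 5 (2S,3R)-2,3-dimethyl-2-(3-oxobutyl)cyclohexan-1-one; 6 triethyl phosphonoacetate
Product: 8 ethyl (2E)-5-[(1S,2R)-1,2-dimethyl-6-oxocyclohexyl]-3-methylpent-2-enoate, via sodium phosphonate anion 7 (not isolated)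
Conditions: 6 (1.3 equiv), NaH (1.2 equiv), THF, 0 °C; then 5, 0 → 50 °C; chromatography to remove the minor Z isomer
Reagents that add atoms: sodium hydride, [Na+].[H-] (sodium only in 7)
Why: Horner–Wadsworth–Emmons olefination, in which the weakly basic stabilised anion should attack only the unhindered methyl ketone (the ring ketone is flanked by quaternary C9) and favour the E enoate, without enough free base to start an aldol cyclisation of the diketone.

**Step 4**
Reactants: 8 ethyl (2E)-5-[(1S,2R)-1,2-dimethyl-6-oxocyclohexyl]-3-methylpent-2-enoate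
Product: 10 ethyl (2E)-5-[(1S,6R)-1,6-dimethyl-2-(triflyloxy)cyclohex-2-en-1-yl]-3-methylpent-2-enoate, via potassium enolate 9 (not isolated)
Conditions: KHMDS (1.05 equiv), THF, −78 °C; then PhNTf2, −78 → −20 °C
Reagents that add atoms: potassium bis(trimethylsilyl)amide, [K+].C[Si](C)(C)[N-][Si](C)(C)C (potassium only in 9); N-phenylbis(trifluoromethanesulfonimide), O=S(=O)(N(c1ccccc1)S(=O)(=O)C(F)(F)F)C(F)(F)F
Why: Kinetic enolisation and O-triflation, where the ring ketone can lose a proton only at C5 and is far more acidic toward a silylamide base than the γ-positions of the enoate, so the C10=C5 enol triflate should form alone.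

**Step 5**
Reactants: 10 ethyl (2E)-5-[(1S,6R)-1,6-dimethyl-2-(triflyloxy)cyclohex-2-en-1-yl]-3-methylpent-2-enoate
Product: 11 (5R,6S)-6-[(3E)-5-hydroxy-3-methylpent-3-en-1-yl]-5,6-dimethylcyclohex-1-en-1-yl triflate
Conditions: DIBAL-H (2.5 equiv), CH2Cl2, −78 °C; aq. potassium sodium tartrate
Reagents that add atoms: none
Why: DIBAL-H 1,2-reduction of the conjugated ester gives the allylic alcohol at low temperature and should leave the alkenyl triflate and the alkene geometry untouched.

**Step 6**
Reactants: 11 (5R,6S)-6-[(3E)-5-hydroxy-3-methylpent-3-en-1-yl]-5,6-dimethylcyclohex-1-en-1-yl triflate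
Product: 12 (5R,6S)-6-[(3E)-5-(tert-butyldimethylsilyloxy)-3-methylpent-3-en-1-yl]-5,6-dimethylcyclohex-1-en-1-yl triflate
Conditions: TBSCl, imidazole, DMF, 0 °C → rt
Reagents that add atoms: tert-butyldimethylsilyl chloride, CC(C)(C)[Si](C)(C)Cl
Why: Standard silyl ether formation masks the primary C15 alcohol for the organochromium, oxidation, strong-base and heating steps that follow.

**Step 7**
Reactants: 13 δ-valerolactone
Product: 15 3-methyltetrahydro-2H-pyran-2-one (racemic), via lithium enolate 14 (not isolated)
Conditions: LDA, THF, −78 °C; then MeI, −78 → −20 °C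
Reagents that add atoms: lithium diisopropylamide, [Li+].CC(C)[N-]C(C)C (lithium only in 14); methyl iodide, CI
Why: Enolate α-alkylation of the lactone with methyl iodide installs the future C19 methyl, and the lack of control at this carbon (C4) is harmless because step 15 makes it planar again.

**Step 8**
Reactants: 15 3-methyltetrahydro-2H-pyran-2-one
Product: 16 methyl 5-hydroxy-2-methylpentanoate (racemic)
Conditions: MeOH, H2SO4 (cat.), reflux; NaHCO3 before concentration
Reagents that add atoms: methanol, CO
Why: Acid-catalysed transesterification in excess methanol opens the δ-lactone to the hydroxy ester, and neutralisation before concentration should prevent relactonisation.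

**Step 9**
Reactants: 16 methyl 5-hydroxy-2-methylpentanoate
Product: 17 methyl 2-methyl-5-oxopentanoate (racemic)
Conditions: TEMPO (cat.), PhI(OAc)2, CH2Cl2, rt
Reagents that add atoms: none
Why: TEMPO-catalysed oxidation of a primary alcohol stops at the aldehyde and leaves the ester alone.

**Step 10**
Reactants: 12 (5R,6S)-6-[(3E)-5-(tert-butyldimethylsilyloxy)-3-methylpent-3-en-1-yl]-5,6-dimethylcyclohex-1-en-1-yl triflate; 17 methyl 2-methyl-5-oxopentanoate
Product: 19 methyl 5-hydroxy-2-methyl-5-RB-pentanoate (epimers at C1 and C4), via alkenylchromium species 18 (not isolated)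
Conditions: CrCl2 (4 equiv), NiCl2 (2 mol%), DMF, rt
Reagents that add atoms: chromium dichloride, Cl[Cr]Cl (chromium and chlorine only in 18)
Why: Nozaki–Hiyama–Kishi coupling, in which nickel-catalysed activation of the alkenyl triflate and transfer to chromium give an alkenylchromium species that should add to the aldehyde but not to the methyl ester, forming C10–C1 with no need for stereocontrol at this stage.

**Step 11**
Reactants: 19 methyl 5-hydroxy-2-methyl-5-RB-pentanoate
Product: 20 methyl 2-methyl-5-oxo-5-RB-pentanoate (epimers at C4)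
Conditions: Dess–Martin periodinane, NaHCO3, CH2Cl2, 0 °C → rt
Reagents that add atoms: none
Why: Buffered Dess–Martin oxidation of the secondary allylic alcohol erases the uncontrolled C1 centre and tolerates the silyl ether, the ester and both alkenes.

**Step 12**
Reactants: 20 methyl 2-methyl-5-oxo-5-RB-pentanoate
Product: 21 methyl (5R)-5-hydroxy-2-methyl-5-RB-pentanoate (1R in halimane numbering; epimers at C4)
Conditions: (S)-2-methyl-CBS-oxazaborolidine (20 mol%), catecholborane, PhMe, −78 °C; MeOH quench, cold dilute NaOH wash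
Reagents that add atoms: none
Why: Corey–Bakshi–Shibata reduction, in which the α-branched alkenyl group (C10 next to quaternary C9) acts as the large substituent and the C2 methylene as the small one, so the (S)-catalyst should deliver hydride to give the 1R carbinol while catecholborane at −78 °C spares the ester and the alkenes.

**Step 13**
Reactants: 21 methyl (5R)-5-hydroxy-2-methyl-5-RB-pentanoate
Product: 22 (5R)-5-hydroxy-2-methyl-5-RB-pentanoic acid (epimers at C4)
Conditions: LiOH, THF/MeOH/H2O, rt; 0.5 M HCl to pH 4, 0 °C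
Reagents that add atoms: lithium hydroxide, [Li+].[OH-] (oxygen of the carboxyl OH)
Why: Saponification of the unhindered methyl ester, with cold and mild acidification so that the allylic alcohol and the primary silyl ether survive.

**Step 14**
Reactants: 22 (5R)-5-hydroxy-2-methyl-5-RB-pentanoic acid
Product: 23 (6R)-3-methyl-6-RB-tetrahydro-2H-pyran-2-one (epimers at C4)
Conditions: EDC·HCl, DMAP, CH2Cl2, rt
Reagents that add atoms: none
Why: Carbodiimide (Steglich-type) lactonisation activates the carboxyl group only, so the C1–O bond is never broken, the 1R configuration is retained and no acid touches the allylic carbinol.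

**Step 15**
Reactants: 23 (6R)-3-methyl-6-RB-tetrahydro-2H-pyran-2-one
Product: 26 (1S,5S,6R,8aR)-5-[(3E)-5-(tert-butyldimethylsilyloxy)-3-methylpent-3-en-1-yl]-1,5,6-trimethyl-1,2,3,5,6,7,8,8a-octahydronaphthalene-1-carboxylic acid, via silyl ketene acetal 24 (not isolated), via silyl ester 25 (not isolated)
Conditions: LDA, TBSCl, HMPA, THF, −78 °C (23 added last), → 0 °C; then PhMe, 105 °C; then K2CO3, MeOH/H2O, rt; pH 5 work-up
Reagents that add atoms: tert-butyldimethylsilyl chloride, CC(C)(C)[Si](C)(C)Cl (this silicon only in 24 and 25)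
Why: Ireland–Claisen rearrangement of a lactone silyl ketene acetal: deprotonation at C4 and O-silylation give the cyclic ketene acetal 24, in which C4 is planar so both C4 epimers of 23 converge, and on heating a concerted suprafacial [3,3] shift forms C4–C5, breaks O–C1 and moves the alkene from C5=C10 to C10=C1. The closest known reaction types are the Claisen ring contraction of silyl enolates of alkenyl lactones to cycloalkenecarboxylic acids and the thermal rearrangement of 2-alkenyl-3,4-dihydro-2H-pyrans to cyclohexenes. Ring A (C1–C2–C3–C4–C5–C10) closes by this C4–C5 bond formation through a bicyclo[2.2.2]octane-like boat transition state (bridgeheads C1 and C4; bridges O–C18, C10=C5 and C2–C3), the only arrangement that leaves C2 cis to C5 on the new ring alkene, while the lactone ring opens and C18 is released as the silyl ester. C5 is controlled by the 1R carbinol centre, because the new bond must form on the ring B face that held the oxygen, which places H5 on the face of the C9 methyl (5R); C4 is controlled by the ring-fixed ketene acetal geometry in the boat, where C18 lies against C10 and the C4 methyl against C6, so the carboxyl ends up trans to H5 and on the face of the C9 side chain (4S). The step needs complete transfer of the C1 configuration to C5 and C4 and a single alkene position; these are secured by the endocyclic ketene acetal, the fixed ring B alkene, the two-carbon C2–C3 tether and bond formation anti to the pseudoaxial C9 methyl, and since C5 carries only hydrogen no regioisomeric or intermolecular path is open. The carbonate work-up cleaves the silyl ester while the primary silyl ether should survive.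

**Step 16**
Reactants: 26 the bicyclic C18 acid
Product: 27 methyl (1S,5S,6R,8aR)-5-[(3E)-5-(tert-butyldimethylsilyloxy)-3-methylpent-3-en-1-yl]-1,5,6-trimethyl-1,2,3,5,6,7,8,8a-octahydronaphthalene-1-carboxylate
Conditions: MeI, K2CO3, DMF, rt
Reagents that add atoms: methyl iodide, CI
Why: O-Alkylation of the carboxylate (SN2 on methyl iodide) esterifies the hindered tertiary acid without acid and without attack at the crowded carbonyl carbon.

**Step 17**
Reactants: 27 the silyl ether methyl ester
Product: 28 methyl (1S,5S,6R,8aR)-5-[(3E)-5-hydroxy-3-methylpent-3-en-1-yl]-1,5,6-trimethyl-1,2,3,5,6,7,8,8a-octahydronaphthalene-1-carboxylate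
Conditions: TBAF, THF, 0 °C → rt
Reagents that add atoms: none
Why: Fluoride-induced desilylation frees the primary allylic alcohol, and the neopentyl-type methyl ester is inert to these conditions.

**Step 18**
Reactants: 28 the C15 alcohol methyl ester; 29 phenylpropiolic acid
Product: 30 methyl (1S,5S,6R,8aR)-1,5,6-trimethyl-5-{(3E)-3-methyl-5-[(3-phenylprop-2-ynoyl)oxy]pent-3-en-1-yl}-1,2,3,5,6,7,8,8a-octahydronaphthalene-1-carboxylate
Conditions: DCC, DMAP (cat.), CH2Cl2, 0 °C → rt
Reagents that add atoms: none
Why: Steglich esterification of the unhindered primary allylic alcohol with the alkynoic acid, with only catalytic DMAP at low temperature to limit conjugate addition to the ynoate.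

**Step 19**
Reactants: 30 the C15 phenylpropiolate
Product: 31 methyl (1S,5S,6R,8aR)-1,5,6-trimethyl-5-[(3E)-3-methyl-5-{[(2Z)-3-phenylprop-2-enoyl]oxy}pent-3-en-1-yl]-1,2,3,5,6,7,8,8a-octahydronaphthalene-1-carboxylate (CNP0296075.1)
Conditions: H2 (1 atm), Pd/CaCO3 poisoned with Pb(OAc)2 (Lindlar catalyst), quinoline, EtOAc, rt; stopped after one equivalent of H2
Reagents that add atoms: none
Why: Lindlar semihydrogenation delivers one equivalent of hydrogen syn to the alkyne on the poisoned palladium surface to give the Z cinnamate, and the two trisubstituted alkenes and the allylic C–O bond should not react with this catalyst.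

**Compound list**
1 | 2-methylcyclohex-2-en-1-one | CC1=CCCCC1=O | starting material
2 | dimethylaluminium (3R)-2,3-dimethylcyclohex-1-en-1-olate (not isolated) | C[Al](C)OC1=C(C)[C@H](C)CCC1 | intermediate
3 | trimethyl{[(3R)-2,3-dimethylcyclohex-1-en-1-yl]oxy}silane | C[Si](C)(C)OC1=C(C)[C@H](C)CCC1 | intermediate
4 | methyl vinyl ketone | CC(=O)C=C | starting material
5 | (2S,3R)-2,3-dimethyl-2-(3-oxobutyl)cyclohexan-1-one | O=C1CCC[C@@H](C)[C@]1(C)CCC(C)=O | intermediate
6 | triethyl phosphonoacetate | CCOC(=O)CP(=O)(OCC)OCC | starting material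
7 | sodium salt of triethyl phosphonoacetate (not isolated) | [Na+].CCOC(=O)[CH-]P(=O)(OCC)OCC | intermediate
8 | ethyl (2E)-5-[(1S,2R)-1,2-dimethyl-6-oxocyclohexyl]-3-methylpent-2-enoate | O=C1CCC[C@@H](C)[C@]1(C)CC/C(C)=C/C(=O)OCC | intermediate
9 | potassium enolate of 8 (not isolated) | [K+].[O-]C1=CCC[C@@H](C)[C@]1(C)CC/C(C)=C/C(=O)OCC | intermediate
10 | ethyl (2E)-5-[(1S,6R)-1,6-dimethyl-2-(triflyloxy)cyclohex-2-en-1-yl]-3-methylpent-2-enoate | FC(F)(F)S(=O)(=O)OC1=CCC[C@@H](C)[C@]1(C)CC/C(C)=C/C(=O)OCC | intermediate
11 | (5R,6S)-6-[(3E)-5-hydroxy-3-methylpent-3-en-1-yl]-5,6-dimethylcyclohex-1-en-1-yl triflate | FC(F)(F)S(=O)(=O)OC1=CCC[C@@H](C)[C@]1(C)CC/C(C)=C/CO | intermediate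
12 | (5R,6S)-6-[(3E)-5-(tert-butyldimethylsilyloxy)-3-methylpent-3-en-1-yl]-5,6-dimethylcyclohex-1-en-1-yl triflate | FC(F)(F)S(=O)(=O)OC1=CCC[C@@H](C)[C@]1(C)CC/C(C)=C/CO[Si](C)(C)C(C)(C)C | intermediate
13 | δ-valerolactone | O=C1CCCCO1 | starting material
14 | lithium enolate of δ-valerolactone (not isolated) | [Li+].[O-]C1=CCCCO1 | intermediate
15 | 3-methyltetrahydro-2H-pyran-2-one, racemic | CC1CCCOC1=O | intermediate
16 | methyl 5-hydroxy-2-methylpentanoate, racemic | COC(=O)C(C)CCCO | intermediate
17 | methyl 2-methyl-5-oxopentanoate, racemic | COC(=O)C(C)CCC=O | intermediate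
18 | RB-chromium dichloride, trivalent chromium (not isolated) | Cl[Cr](Cl)C1=CCC[C@@H](C)[C@]1(C)CC/C(C)=C/CO[Si](C)(C)C(C)(C)C | intermediate
19 | methyl 5-hydroxy-2-methyl-5-RB-pentanoate, epimers at C1 and C4 | COC(=O)C(C)CCC(O)C1=CCC[C@@H](C)[C@]1(C)CC/C(C)=C/CO[Si](C)(C)C(C)(C)C | intermediate
20 | methyl 2-methyl-5-oxo-5-RB-pentanoate, epimers at C4 | COC(=O)C(C)CCC(=O)C1=CCC[C@@H](C)[C@]1(C)CC/C(C)=C/CO[Si](C)(C)C(C)(C)C | intermediate
21 | methyl (5R)-5-hydroxy-2-methyl-5-RB-pentanoate, epimers at C4 | COC(=O)C(C)CC[C@@H](O)C1=CCC[C@@H](C)[C@]1(C)CC/C(C)=C/CO[Si](C)(C)C(C)(C)C | intermediate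
22 | (5R)-5-hydroxy-2-methyl-5-RB-pentanoic acid, epimers at C4 | OC(=O)C(C)CC[C@@H](O)C1=CCC[C@@H](C)[C@]1(C)CC/C(C)=C/CO[Si](C)(C)C(C)(C)C | intermediate
23 | (6R)-3-methyl-6-RB-tetrahydro-2H-pyran-2-one, epimers at C4 | CC1CC[C@@H](OC1=O)C2=CCC[C@@H](C)[C@]2(C)CC/C(C)=C/CO[Si](C)(C)C(C)(C)C | intermediate
24 | (2R)-6-(tert-butyldimethylsilyloxy)-5-methyl-2-RB-3,4-dihydro-2H-pyran (not isolated) | CC1=C(O[Si](C)(C)C(C)(C)C)O[C@H](CC1)C2=CCC[C@@H](C)[C@]2(C)CC/C(C)=C/CO[Si](C)(C)C(C)(C)C | intermediate
25 | tert-butyldimethylsilyl ester of acid 26 (not isolated) | CC(C)(C)[Si](C)(C)OC(=O)[C@@]1(C)CCC=C2[C@H]1CC[C@@H](C)[C@]2(C)CC/C(C)=C/CO[Si](C)(C)C(C)(C)C | intermediate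
26 | (1S,5S,6R,8aR)-5-[(3E)-5-(tert-butyldimethylsilyloxy)-3-methylpent-3-en-1-yl]-1,5,6-trimethyl-1,2,3,5,6,7,8,8a-octahydronaphthalene-1-carboxylic acid | OC(=O)[C@@]1(C)CCC=C2[C@H]1CC[C@@H](C)[C@]2(C)CC/C(C)=C/CO[Si](C)(C)C(C)(C)C | intermediate
27 | methyl ester of 26 | COC(=O)[C@@]1(C)CCC=C2[C@H]1CC[C@@H](C)[C@]2(C)CC/C(C)=C/CO[Si](C)(C)C(C)(C)C | intermediate
28 | methyl (1S,5S,6R,8aR)-5-[(3E)-5-hydroxy-3-methylpent-3-en-1-yl]-1,5,6-trimethyl-1,2,3,5,6,7,8,8a-octahydronaphthalene-1-carboxylate | COC(=O)[C@@]1(C)CCC=C2[C@H]1CC[C@@H](C)[C@]2(C)CC/C(C)=C/CO | intermediate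
29 | phenylpropiolic acid | OC(=O)C#Cc1ccccc1 | starting material
30 | C15 phenylpropiolate of 28 | COC(=O)[C@@]1(C)CCC=C2[C@H]1CC[C@@H](C)[C@]2(C)CC/C(C)=C/COC(=O)C#Cc1ccccc1 | intermediate
31 | methyl (1S,5S,6R,8aR)-1,5,6-trimethyl-5-[(3E)-3-methyl-5-{[(2Z)-3-phenylprop-2-enoyl]oxy}pent-3-en-1-yl]-1,2,3,5,6,7,8,8a-octahydronaphthalene-1-carboxylate | COC(=O)[C@@]1(C)CCC=C2[C@H]1CC[C@@H](C)[C@]2(C)CC/C(C)=C/COC(=O)/C=C\c1ccccc1 | target

**Totals**
Total step count: 19. Longest linear sequence: 16 steps (steps 1–6 and 10–19); steps 7–9 form the three-step side branch to aldehyde 17.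

**Steps most likely to fail**

Step 15. The boat-shaped rearrangement next to quaternary C9 may be slower than decomposition of the silyl ketene acetal (C-silylation, or ionisation and elimination at the allylic C1–O bond), so that little ring A product forms. The fallback keeps the same bond reorganisation but runs it on the neutral enol ether, setting out from 23 and returning at 26. Lactone 23 is reduced with DIBAL-H (PhMe, −78 °C) to the lactol F1. This is dehydrated with MsCl and Et3N (CH2Cl2, 0 °C to reflux) to the 2-alkenyl-5-methyl-3,4-dihydro-2H-pyran F2, in which C4 is again planar. Heating F2 in toluene in a base-washed sealed tube at about 200–230 °C should give, by the thermal Claisen rearrangement of 2-alkenyl-dihydropyrans through the same boat, the C18 aldehyde F3. Pinnick oxidation (NaClO2, NaH2PO4, 2-methylbut-2-ene, t-BuOH/H2O) then gives acid 26.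

Step 10. Activation of the hindered alkenyl triflate beside quaternary C9 and transfer to chromium may be slow, so that reduction of the triflate or self-coupling of the aldehyde takes over. The fallback replaces the chromium chemistry by an alkenyllithium addition, setting out from 12 and returning at 19. Triflate 12 is stannylated with hexamethylditin, Pd(PPh3)4 (zerovalent palladium) and LiCl in refluxing THF to give the trimethyl-RB-stannane F4. Tin–lithium exchange with one equivalent of MeLi (THF, −78 °C) gives RB-lithium F5, which is added at −78 °C to aldehyde 17. At that temperature the aldehyde should react well ahead of the methyl ester, and the product is 19.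

Step 12. Hydride delivery to the twisted, crowded enone may show poor facial discrimination, and a mixture at C1 would pass through step 15 as a mixture at C4 and C5. The fallback gives up reagent control and relies on the stereospecificity of the rearrangement, setting out from 19 and returning at 26. Alcohol 19, as both C1 epimers, is saponified and lactonised under the conditions of steps 13 and 14 without passing through 20 and 21. This gives 22 and 23 together with the 1S hydroxy acid F6 and the 1S lactone F7. The lactone mixture is taken through the conditions of step 15. Lactone 23 should give 26, and F7 should pass through the 1S silyl ketene acetal F8 and the diastereomeric silyl ester F9 to the 4R,5S acid F10. Acids 26 and F10 differ in the configuration of C4 and C5 relative to C8 and C9; they are diastereomers and should be separable by chromatography, as the acids or as methyl esters after step 16. The cost is at most half of the material.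

**Further compounds**
F1 | step 15 | (6R)-3-methyl-6-RB-tetrahydro-2H-pyran-2-ol (lactol, mixture at C2 and C3 of the pyran) | CC1CC[C@@H](OC1O)C2=CCC[C@@H](C)[C@]2(C)CC/C(C)=C/CO[Si](C)(C)C(C)(C)C
F2 | step 15 | (2R)-5-methyl-2-RB-3,4-dihydro-2H-pyran | CC1=CO[C@H](CC1)C2=CCC[C@@H](C)[C@]2(C)CC/C(C)=C/CO[Si](C)(C)C(C)(C)C
F3 | step 15 | (1S,5S,6R,8aR)-5-[(3E)-5-(tert-butyldimethylsilyloxy)-3-methylpent-3-en-1-yl]-1,5,6-trimethyl-1,2,3,5,6,7,8,8a-octahydronaphthalene-1-carbaldehyde | O=C[C@@]1(C)CCC=C2[C@H]1CC[C@@H](C)[C@]2(C)CC/C(C)=C/CO[Si](C)(C)C(C)(C)C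
F4 | step 10 | trimethyl-RB-stannane | C[Sn](C)(C)C1=CCC[C@@H](C)[C@]1(C)CC/C(C)=C/CO[Si](C)(C)C(C)(C)C
F5 | step 10 | RB-lithium | [Li]C1=CCC[C@@H](C)[C@]1(C)CC/C(C)=C/CO[Si](C)(C)C(C)(C)C
F6 | step 12 | (5S)-5-hydroxy-2-methyl-5-RB-pentanoic acid (1S epimer of 22) | OC(=O)C(C)CC[C@H](O)C1=CCC[C@@H](C)[C@]1(C)CC/C(C)=C/CO[Si](C)(C)C(C)(C)C
F7 | step 12 | (6S)-3-methyl-6-RB-tetrahydro-2H-pyran-2-one (1S epimer of 23) | CC1CC[C@H](OC1=O)C2=CCC[C@@H](C)[C@]2(C)CC/C(C)=C/CO[Si](C)(C)C(C)(C)C
F8 | step 12 | (2S)-6-(tert-butyldimethylsilyloxy)-5-methyl-2-RB-3,4-dihydro-2H-pyran | CC1=C(O[Si](C)(C)C(C)(C)C)O[C@@H](CC1)C2=CCC[C@@H](C)[C@]2(C)CC/C(C)=C/CO[Si](C)(C)C(C)(C)C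
F9 | step 12 | tert-butyldimethylsilyl ester of the 4R,5S acid | CC(C)(C)[Si](C)(C)OC(=O)[C@]1(C)CCC=C2[C@@H]1CC[C@@H](C)[C@]2(C)CC/C(C)=C/CO[Si](C)(C)C(C)(C)C
F10 | step 12 | (1R,5S,6R,8aS)-5-[(3E)-5-(tert-butyldimethylsilyloxy)-3-methylpent-3-en-1-yl]-1,5,6-trimethyl-1,2,3,5,6,7,8,8a-octahydronaphthalene-1-carboxylic acid (4R,5S diastereomer of 26) | OC(=O)[C@]1(C)CCC=C2[C@@H]1CC[C@@H](C)[C@]2(C)CC/C(C)=C/CO[Si](C)(C)C(C)(C)C
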